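Monomer in chains is the product, and the closed runs tell us how it accumulates in each vessel.

| flask | free monomer | transfer agent | pre-initiator | remark | time |
|---|---|---|---|---|---|
| Saturday's | 0.050 M | 0.015 M | 0.14 mM | run made earlier |  |
| Sunday's | 0.025 M | 0.015 M | 0.14 mM | run made earlier |  |
| Wednesday's | 0.038 M | 0.015 M | 0.14 mM | run made earlier |  |
| Tuesday's | 0.050 M | 0.015 M | 0.070 mM | run made earlier |  |
| south-west | 0.050 M | 0.0150 M | 0.14 mM | a single well-mixed tank run continuously and read at steady state, 30 h in it on average |  |
| east | 0.050 M (fed, over 15.0 h) | 0.0150 M | 0.14 mM | a stirred flask in which free monomer is dosed at a steady rate over 15.0 h without added volume, worked up at 30 h | 30 h |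
| north | 0.050 M | 0.0150 M | 0.14 mM | everything together in a closed stirred flask, run for 30 h | 30 h |

| run | time / h | monomer in chains / % | free monomer / % |
|---|---|---|---|
| Saturday's | 1.50 | 0 | 100.1 |
| Saturday's | 5.00 | 0.2 | 99.1 |
| Saturday's | 8.00 | 1.9 | 97.8 |
| Saturday's | 12.0 | 4.7 | 94.0 |
| Saturday's | 20.0 | 15.8 | 84.5 |
| Saturday's | 25.0 | 22.1 | 77.0 |
| Saturday's | 30.0 | 29.4 | 70.5 |
| Sunday's | 2.50 | 0 | 100.0 |
| Sunday's | 5.00 | 0.3 | 99.5 |
| Sunday's | 8.00 | 2.4 | 97.7 |
| Sunday's | 10.0 | 2.6 | 96.8 |
| Sunday's | 12.0 | 2.6 | 94.9 |
| Sunday's | 15.0 | 6.2 | 92.9 |
| Sunday's | 20.0 | 12.1 | 87.0 |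
| Wednesday's | 1.33 | 0.1 | 100.9 |
| Wednesday's | 2.00 | 0.1 | 99.6 |
| Wednesday's | 3.00 | 0 | 100.3 |
| Wednesday's | 5.00 | 0.7 | 99.3 |
| Wednesday's | 8.00 | 1.8 | 97.9 |
| Wednesday's | 12.0 | 4.8 | 95.3 |
| Wednesday's | 20.0 | 14.5 | 86.1 |
| Tuesday's | 1.50 | 0 | 100.4 |
| Tuesday's | 5.00 | 0 | 98.2 |
| Tuesday's | 8.00 | 1.1 | 99.1 |
| Tuesday's | 12.0 | 2.4 | 97.3 |
| Tuesday's | 20.0 | 7.8 | 91.8 |

(readings scatter by 0.5 percentage points)

* the set-up with the highest amount of monomer in chains at the outlet or at the end, in percent of the free monomer put in ("none" if the first two lie within 2 percentage points) (south-west / east / north / none)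
* amount of monomer in chains at the outlet or at the end, in percent of the free monomer put in, south-west
* amount of monomer in chains at the outlet or at the end, in percent of the free monomer put in, east
* amount of monomer in chains at the outlet or at the end, in percent of the free monomer put in, north

- the stated concentrations are those of everything mixed, before any reaction; amounts are the same in each set-up
- the analysis behind the earlier runs scatters by 0.5 percentage points, standard deviation
- the feed brings no volume worth counting
- the earlier runs were made in a closed, stirred flask

We carry one quantity, the exposure, which is minus the natural logarithm of the fraction of free monomer left: Saturday's run reads 0.350 at 30.0 h. Our bench rule says exposure grows as [pre-initiator] times time squared, as for free monomer lost pseudo-first-order to something released steadily from the pre-initiator. Tuesday's run, with half the pre-initiator, reads 0.508 of Saturday's exposure at 20.0 h. From 20.0 h to 30.0 h, Saturday's exposure rises by a factor of 2.08, where the rule asks 2.25. The border shows in Sunday's run: at half the free monomer its exposure is 0.827 of Saturday's at the same time, where the rule expects equality, so thin monomer falls short of the rule.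

North repeats Saturday's run, giving 29.5%. In east, a parcel dosed at time s sees exposure in proportion to t² − s², and the mean s² over the feed is a third of its length squared, giving 27.4%, likely high by Sunday's border. For the south-west tank we replace −ln(1−x) by x/(1−x), giving 25.9%, our roughest step. North leads east, second in our reckoning, by 2.1 percentage points, over the margin of 2 points, and east is likely high, so we choose north, with the tank figure as the weak point of that choice. The forecast, which makes the same choice, gives 25% for south-west, 25% for east, 29.3% for north and names north as best, reasoning that “North simply repeats Saturday's run”.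

The simulation gives 28.1% for south-west, where we had 25.9%, 26.6% for east and 29.4% for north, so the best is none: south-west stands second, 1.3 points behind north, inside the margin of 2 points.

    free monomer + initiator → living end + monomer in chains (k = 0.00200 M⁻¹ s⁻¹)
    free monomer + living end → monomer in chains + living end, rate k2*[living end]*[free monomer] (k = 0.0780 M⁻¹ s⁻¹)
    living end + transfer agent → dead chain (kL = 2.40 × 10⁻⁴ M⁻¹ s⁻¹)
    free monomer + initiator → spent initiator (k = 1.10 × 10⁻⁴ M⁻¹ s⁻¹)
    pre-initiator → initiator (k = 1.10 × 10⁻⁵ s⁻¹)

In north at 30.0 h, growth at living ends uses free monomer 400 times as fast as the first addition to initiator, with half-lives of 35 h against 590 d. North's exposure of 0.348 is therefore a measure of growth at living ends, which stand at 6.98 × 10⁻⁵ M beside 6.80 × 10⁻⁶ M of initiator. For north with 2.4 × 10⁻⁴ M of pre-initiator, read at the same time, exposure scales to 0.599, which means 45.1% in chains; the simulation gives 44.6%.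

The numbers in the tables stem from a simulated flask with constants of no real substance, noise included.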